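| flask | substrate | product | remark | time |
|---|---|---|---|---|
| summer | 2.1 M | 0.105 M | the very flask that is asked about, followed so far |  |
| noon | 1.1 M | 0.105 M | run made earlier |  |
| flask | 2.1 M | 0.105 M |  | 15 h |

| run | time / h | product / % | crystals / % | substrate / % |
|---|---|---|---|---|
| summer | 0.500 | 12.2 | 11.3 | 83.4 |
| summer | 1.50 | 19.8 | 19.8 | 63.6 |
| summer | 3.00 | 29.0 | 25.7 | 46.1 |
| summer | 5.00 | 37.4 | 37.1 | 36.8 |
| noon | 1.33 | 22.2 | 19.5 | 67.7 |
| noon | 4.00 | 35.6 | 31.2 | 43.1 |
| noon | 6.00 | 41.4 | 40.0 | 34.7 |
| noon | 10.0 | 53.1 | 52.1 | 27.7 |

(standard deviation of a reading: 1 percentage point)

- product is meant together with its crystals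
- solid, in amounts per volume of the solution: crystals
- candidate steps: substrate -> product; substrate <-> dormant form; crystals <-> product; substrate + product -> 2 product
- the amount asked counts what is there less what was charged of it

1. the product and crystals together standing at 15 h, as a percentage of the substrate charged (less the product that was charged)
2. the change that raises the amount of product and crystals together at 15 h, in percent of the substrate charged most ("none" if none brings more than 2 percentage points) (teal / grey / none)
3. amount of product and crystals together at 15 h, in percent of the substrate charged, after grey

- teal: doubling the dissolution coefficient of the product, all else as stated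
- grey: doubling the solubility of the product, all else as stated

Early in the summer run, by 1.50 h, substrate has lost 36 percentage points but product has gained 15 points, so the balance places the rest in the dormant form. Product minus crystals, the dissolved part, averages 0.0236 M in the summer run and 0.0261 M in the noon run, about one level. Substrate + product -> 2 product therefore reads as pseudo-first-order in substrate.

Take the mean turnover: product gained per hour per unit of free substrate, with the substrate curve replaced by its mean over the window. The summer run from 1.50 h to 5.00 h gives 0.100 h⁻¹. At 5.00 h substrate and dormant form together, the pool, stand by the balance at 67.6%, of which substrate is a share, as read, of 0.544. A pool shrinking at turnover times share leaves y at 60.8%.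

The weak link is the turnover. The noon run from 4.00 h to 10.0 h gives a lower 0.0824 h⁻¹, with share 0.491. The means of the two runs, turnover 0.0913 h⁻¹ and share 0.518, give y = 57.9%. Grey is taken here to double the dissolved level and so the turnover; reckoned from 1.50 h, that gives an estimate of 76.2%. Teal, which speeds the approach to that level, is given no gain in this reckoning.

The forecast says 56%, grey and 80%, on the ground that “Doubling solubility doubles the rate”; its y lies 1.9 points below the reckoning above, and its figure after grey lies 3.8 points above it.

The flask gives 57.4%; grey adds 21 points, teal −3.5 points, and grey stands at 78.0%.

    substrate → product (k = 2.10 × 10⁻⁸ s⁻¹)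
    substrate ⇌ dormant form (K = 0.820, k = 6.10 × 10⁻⁵ s⁻¹)
    crystals ⇌ product, rate k3*(cs3 - [product]) while solid is left; crystals form when [product] > cs3 (solubility = 27.0 mM, k = 0.00470 s⁻¹)
    substrate + product → 2 product (k = 8.40 × 10⁻⁴ L mol⁻¹ s⁻¹)

Between 7.50 h and 15.0 h this flask's own states give a turnover of 0.0889 h⁻¹, against the carried 0.0913 h⁻¹. The same flask read at 2.5 d is the neighbour: the carried turnover and share, run on from 5.00 h, leave a pool of 5.02% and y = 95.0%. That neighbour gives 93.8%, with substrate at 3.13% and dormant form at 3.05%.

(The earlier runs and the new flask were generated by integration from invented constants, and the scatter is random.)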